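In a one-step world, starting material and partner would meet directly, target would rise fastest at the first moment, and the rate would slow by the two fractions still unspent, towards a ceiling of 0.70 of the charge, with partner as limiting reagent.

| flask | starting material | partner | temperature | remark | time |
|---|---|---|---|---|---|
| spring | 0.14 M | 0.70 equiv | 95 °C | run made earlier |  |
| midnight | 0.20 M | 0.70 equiv | 106 °C | run made earlier |  |
| dawn | 0.31 M | 0.70 equiv | 95 °C | run made earlier |  |
| theta | 0.14 M (in portions, 3, over 1.5 h) | 0.700 equiv | 100 °C | first portion at the start, last at 1.5 h | 8.0 h |
| epsilon | 0.14 M (fed, over 1.5 h) | 0.700 equiv | 100 °C | all else is in the flask from the start; the feed brings no volume worth counting | 8.0 h |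
| beta | 0.14 M | 0.700 equiv (fed, over 1.5 h) | 100 °C | all else is in the flask from the start; the feed brings no volume worth counting | 8.0 h |
| gamma | 0.14 M | 0.700 equiv (fed, over 1.5 h) |  | the addition at 80 °C, then warmed to 100 °C; the feed brings no volume worth counting | 8.0 h |

| run | time / h | target / % |
|---|---|---|
| spring | 0.417 | 0.5 |
| spring | 0.667 | 1.8 |
| spring | 1.33 | 3.7 |
| spring | 2.50 | 10.4 |
| spring | 5.00 | 20.2 |
| midnight | 0.667 | 8.0 |
| midnight | 2.00 | 25.3 |
| midnight | 4.00 | 31.7 |
| midnight | 6.00 | 32.2 |
| midnight | 8.00 | 30.7 |
| dawn | 1.50 | 8.2 |
| dawn | 3.00 | 18.3 |
| dawn | 5.00 | 26.5 |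
| dawn | 6.00 | 27.3 |
| dawn | 8.00 | 28.6 |

(readings scatter by 0.3 percentage points)

- percentages count the starting material that a species holds: one homo product or idle adduct or side product counts as two
- target is meant together with its idle adduct and crystals
- solid, in amounts per volume of the solution: crystals
- the numbers in the tables scatter by 0.3 percentage points (one standard deviation)
- what may be going on: starting material -> intermediate; partner + intermediate -> target; 2 intermediate -> homo product; starting material + target <-> idle adduct; crystals <-> target; starting material + target -> side product
- in an amount of target, one idle adduct counts as one target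

I read the rate first, as fractions of the charge. The midnight run gained 0.130 h⁻¹ between 0.667 h and 2.00 h. At 31.7 % of target, a one-step world would keep 68.3 % of the starting material and 54.7 % of the partner, so about 0.0486 h⁻¹ should have remained. Yet from 4.00 h to 8.00 h the reading went from 31.7 % to 30.7 %, so a further brake stopped the curve on a plateau, at 0.460 of the ceiling there and 0.409 in the dawn run.

Over the middle stretch the spring run gained 0.0392 h⁻¹ and the stronger dawn run 0.0410 h⁻¹, but the early readings stood apart, 8.2 % at 1.50 h in the dawn run against 3.7 % at 1.33 h in the spring run, so I read no order from these rates. Between the spring and midnight rates, whose runs differ in charge as well as temperature, I put 100 °C roughly at 0.0675 h⁻¹. With a plateau read at 0.304, a share of 0.434 of the ceiling, I reckoned filling at 4.50 h. I carried the fill count, the number of such fillings that the flask's hours hold at this pace: 1.78. Even with the whole 1.5 h of addition added, I reckoned filling done by 6.00 h, before 8.0 h, so I expected four flasks alike near 0.304.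

1. the best flask by amount of target, in percent of the starting material charged; "all alike" if 1.5 percentage points covers them all (theta / epsilon / beta / gamma / all alike)
2. amount of target at the end, in percent of the starting material charged, theta
3. amount of target at the end, in percent of the starting material charged, epsilon
4. amount of target at the end, in percent of the starting material charged, beta
5. amount of target at the end, in percent of the starting material charged, gamma

The forecast differed from me in naming epsilon as best, with 32 %, 33 %, 27 % and 30 % for theta, epsilon, beta and gamma, because “the steady feed helps slightly more than portions”.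

The flasks gave 28.5 %, 28.6 %, 28.6 % and 28.2 %, a spread of 0.40 percentage points: all alike.

    starting material → intermediate (k = 9.91 × 10⁻⁵ s⁻¹, Ea = 107 kJ mol⁻¹)
    partner + intermediate → target (k = 0.00123 M⁻¹ s⁻¹, Ea = 95.0 kJ mol⁻¹)
    2 intermediate → homo product (k = 9.46 × 10⁻⁴ M⁻¹ s⁻¹, Ea = 71.0 kJ mol⁻¹)
    starting material + target ⇌ idle adduct, settled at all times (K = 239 M⁻¹, ΔH = 21.0 kJ mol⁻¹)
    crystals ⇌ target, rate k5*(cs5 - [target]) while solid is left; crystals form when [target] > cs5 (solubility = 47.0 mM, k = 4.53 × 10⁻⁴ s⁻¹)
    starting material + target → side product (k = 0.00623 M⁻¹ s⁻¹, Ea = 81.0 kJ mol⁻¹)
    (constants at 100 °C)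

On its own result, beta counted 1.89 fills, and left ten times as long it gave 29.5 % at 80.0 h. The largest single effect among those taken away in beta was the joining of starting material and target to idle adduct: beta without that joining gave 14.6 % against 28.6 %. In beta's neighbour with 2.80 equiv of partner, the ceiling became the whole charge, so my share gave 43.4 % at 1.24 fills, and that flask gave 39.8 %.

The readings stem from a simulated flask on assumed constants, noise included.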